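## The problem

The target is a flavone in which C3 and C2' are tied together by a three-atom bridge. Flavone numbering is used throughout: O1, C2–C4, C4a, C5–C8 and C8a for the chromone, C1'–C6' for ring B, and C9 (methylene on C3), C10 and O11 (on C2') for the bridge. The bridge closes a seven-membered oxepine that is fused to the pyranone across C2–C3 and to ring B across C1'–C2'. Ring A is fully differentiated (chelated 5-OH, 6-(E)-3-methylbut-1-enyl, 7-OMe, 8-H), so C6 must be told from C8 and the 5-oxygen from the 7-oxygen. The only stereocentre is C10 (S; priorities O11 > C(CH3)2OOH > C9 > H). Nothing else in the molecule can control it, so it has to come from a reagent, and afterwards it is at risk only if the C10–O11 bond is broken or C10 ionises, which matters because C10 is allylic in every isopropenyl precursor. The tertiary hydroperoxide will not survive phosphines, boranes, low-valent metals, thiols or strong acid. The electron-rich styrene-type alkene at C6 is open to electrophiles, radicals and acid, and the chromone accepts nucleophiles at C2 with opening of the pyranone. The feature that makes the plan possible is that O11 is an aryl ether on C2', and C2' is ortho to C1', which carries C2 of the chromone. The unit C2=C3–C4=O makes ring B a vinylogous aryl ketone, so a fluoride on C2' can be displaced by the C10 oxygen and the ether bond is made at the arene, not at the stereocentre.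

## Retrosynthesis

**Peroxide last (20 ⇒ 19 ⇒ 18).** The bond between the quaternary carbon and the peroxide oxygen is cut, together with the O-protecting groups. The hydroperoxide of 20 is traced to the triethylsilyl peroxide 19 and this to the isopropenyl compound 18, by Markovnikov addition of H and OO across the 1,1-disubstituted alkene. An O–O bond could not be carried through base, borane or palladium, and displacement at a tertiary carbinol would need a cation next to the C10–O11 bond; a neutral radical hydrofunctionalisation avoids both. Compound 18 contains no peroxide. The forward step must choose the isopropenyl group over the 1,2-disubstituted alkene at C6, and the final deprotection must be mild.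

**Oxepine by aryl–oxygen bond formation (18 ⇒ 17).** The O11–C2' bond is cut. The neighbouring cut, O11–C10, would ask for an SN2 reaction with inversion at a secondary allylic carbon, where SN2' and ionisation compete. Cutting C3–C9 would require a nucleophilic chromone C3, which has no good equivalent. The precursor 17 is an open 2'-fluoroflavone carrying the (S)-carbinol. The forward step is an intramolecular SNAr that must beat addition of the alkoxide to C2.

**The stereocentre (17 ⇒ 16).** The C10–H bond is cut, and carbinol 17 comes from the isopropenyl ketone 16 by catalyst-controlled reduction. The ketone does three jobs: it is the handle by which C9 is attached, it keeps the alkene electron-poor while ring A is iodinated, and it offers a clear large/small difference to the reduction catalyst. Adding an isopropenyl metal to an aldehyde would be the alternative and is harder to make selective.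

**Ring A substituents (16 ⇒ 15 ⇒ 13 + 14 ⇒ 12).** The C6–alkenyl bond is cut to iodide 13 and the commercial (E)-alkenylboronate 14, and the C6–I bond to flavone 12. The order is dictated by the free 5-hydroxyl, which directs iodination to C6 and is therefore protected (15 ⇒ 16) only after the coupling. Installing the alkene on the acetophenone would lose this control, because either ortho oxygen could then close the pyranone.

**Pyranone (12 ⇒ 11 ⇒ 10).** The O1–C2 bond is cut, and the flavone is the cyclodehydration product of triketone 10. The acid that closes the ring also removes the temporary groups, and the 4'-oxygen is then re-protected as a MOM ether, a group that resists the alkoxide and the fluoride of the ring closure.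

**C3 side chain (10 ⇒ 6 + 9; 9 ⇒ 7).** The C3–C9 bond is cut to the 1,3-diketone 6 and the bromomethyl isopropenyl ketone 9. The central carbon of a β-diketone is the one reliably nucleophilic form of flavone C3. Compound 9 is made from the enone 7 through its silyl enol ether 8.

**Diketone (6 ⇒ 2 + 4; 2 ⇒ 1; 4 ⇒ 3).** The bond between the methylene and the ring B carbonyl is cut (Baker–Venkataraman logic). The partners are the mono-MOM acetophenone 2, from the symmetric 1, and the silyl-protected acid derivative 4, from 3 and used as its acid chloride 5. Ring A is still symmetric here, so no regiochemical question arises before step 8.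

## Roads not taken

**Alternative 1:** The cut is C4–C4a, with ring A delivered as the 3,5-dimethoxyphenyl ether of the enol oxygen at C2. Forward, the acid A1 (a 5-aryloxy-2,3-dihydro-1-benzoxepine-4-carboxylic acid with a quaternary ester carbon on C10) would be activated and would acylate the dimethoxyphenoxy ring ortho to its oxygen, giving A2. This is an intramolecular Friedel–Crafts reaction of the kind that turns β-aryloxyacrylic acids into chromones.
- Merits: ring A is symmetric, so the acylation has a single outcome. The oxepine and C10 exist before the chromone, so the aryl ether can be made under direct ortho-carbonyl activation. The future hydroperoxide carbon travels as a robust ester.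
- Weak points: A2 has a 5-methyl ether and nothing at C6, so selective demethylation, iodination and alkenylation all fall on the tetracycle. The hindered ester must then be saponified and converted to OOH by decarboxylative oxygenation (Barton ester, O2) beside a styrene. The enol ether acid can hydrolyse and decarboxylate in the acylating acid.
- Comparison: this road is better in two respects, since it needs no late choice between two alkenes and its aryl ether formation is more strongly activated. Against that the chosen plan sets a shorter sequence, a 5-oxygen that is never a methyl ether, and a hydroperoxide carbon that needs no C–C cleavage.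

**Alternative 2:** The cut removes ring B (C1'–C2' and C5'–C6'). Forward, the 2-ethynylchromone A3, whose C10 oxygen carries a 1-alkoxy-1,3-bis(silyloxy)diene, would undergo an intramolecular Diels–Alder reaction. Loss of silanol and desilylation would give A4, the isopropenyl analogue of the target with free phenols.
- Merits: ring B, the aryl ether and the oxepine arise in one operation. No halogenated ring B and no question of SNAr activation are involved. Tether and polarity fix the regiochemistry, and from A3 onward it is the shortest road.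
- Weak points: the dienol ether sits on an allylic ester oxygen, so a [3,3] shift of the Ireland–Claisen type competes and would erase the C10–O11 bond and the stereocentre. The diene has to be generated with amide base beside an alkynyl chromone (a strong Michael acceptor) and a chelated phenol. The cycloaddition must close a seven-membered ring through a short, partly sp2 tether. A4 would then be peroxidised with free phenols, which retard radical chains.
- Comparison: it is better in convergence. The chosen plan sets against it that every bond is formed by a separate, well-known reaction, that C10 never sits in an array able to rearrange, and that the phenols are protected in the radical step.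

**Alternative 3:** The cut is C2–C3. Forward, the keto ester A5 would be treated with LiN(SiMe3)2; the ketone enolate attacks the ring B ester in an intramolecular Claisen condensation and closes the oxepine as the enolised 1,3-diketone A6. Acid would then close the pyranone.
- Merits: the aryl ether is made intermolecularly on a ring B ester in which fluorine is directly ortho to the carbonyl, so its activation is not in doubt. The C2–C3 bond is the classical flavone diketone bond.
- Weak points: a seven-membered Claisen closure is slow and reversible and competes with intermolecular condensation. Ring A in A6 is 2-hydroxy-4,6-dimethoxy, so after pyranone closure the 5-oxygen is a methyl ether whose removal needs a boron or aluminium halide beside an ionisable allylic aryl ether at C10. C6 still has to be iodinated and alkenylated, and the chiral chain ketone has to be built separately.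
- Comparison: it is better in the certainty of the aryl–oxygen bond. The chosen plan sets against it an irreversible closure on a substrate in which C9 and ring B are held cis on C2=C3, no Lewis-acid demethylation, and fewer steps.

Key step: step 12

Assumption: 1-bromo-3-methylbut-3-en-2-one (9) is not relied on as a catalogue item and is made in step 4. The 4'-oxygen is carried as a MOM ether in the key step because an aryl silyl ether would be attacked by the alkoxide and by the fluoride that the step releases.

## Route

Step 1
Reactants: 1 1-(2,6-dihydroxy-4-methoxyphenyl)ethan-1-one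
Product: 2 1-[2-hydroxy-4-methoxy-6-(methoxymethoxy)phenyl]ethan-1-one
Conditions: MOMCl (1.1 equiv), iPr2NEt, CH2Cl2, 0 °C → rt
Reagents that add atoms: chloromethyl methyl ether COCCl
Why: MOM protection of a phenol; after the first hydroxyl has reacted the second stays hydrogen-bonded to the ketone, so the mono-ether should dominate, and the two hydroxyls of 1 are equivalent, so there is no regiochemical question.

Step 2
Reactants: 3 2-fluoro-4-hydroxybenzoic acid
Product: 4 tert-butyldimethylsilyl 4-[(tert-butyldimethylsilyl)oxy]-2-fluorobenzoate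
Conditions: TBSCl (2.3 equiv), imidazole, DMF, rt
Reagents that add atoms: tert-butyldimethylsilyl chloride CC(C)(C)[Si](C)(C)Cl
Why: Silylation of both acidic oxygens; the silyl ester is a masked acid that can be turned into the acid chloride under neutral conditions, and the aryl silyl ether protects the phenol during acylation.

Step 3
Reactants: 2 1-[2-hydroxy-4-methoxy-6-(methoxymethoxy)phenyl]ethan-1-one; 4 tert-butyldimethylsilyl 4-[(tert-butyldimethylsilyl)oxy]-2-fluorobenzoate
Product: 6 1-{4-[(tert-butyldimethylsilyl)oxy]-2-fluorophenyl}-3-[2-hydroxy-4-methoxy-6-(methoxymethoxy)phenyl]propane-1,3-dione, via acid chloride 5 (not isolated)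
Conditions: 4: (COCl)2, DMF (cat.), CH2Cl2, 0 °C → rt, evaporate; 2: LiN(SiMe3)2 (3.2 equiv), THF, −78 °C, then 5, −78 → 0 °C
Reagents that add atoms: none
Why: Oxalyl chloride/DMF converts the silyl ester into the acid chloride without touching the aryl silyl ether; the phenoxide–enolate dianion of 2 is then acylated on carbon (Baker–Venkataraman-type Claisen acylation, any O-acyl isomer rearranging under the excess base), and the third equivalent of base holds the product as its enolate. Low temperature keeps the enolate oxygen from displacing the ortho-fluorine.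

Step 4
Reactants: 7 3-methylbut-3-en-2-one
Product: 9 1-bromo-3-methylbut-3-en-2-one, via silyl enol ether 8 (not isolated)
Conditions: Me3SiOSO2CF3, Et3N, CH2Cl2, 0 °C; then NBS, −78 → 0 °C; used at once as a solution
Reagents that add atoms: N-bromosuccinimide O=C1CCC(=O)N1Br
Why: The ketone has a single enolisable position, so soft enolisation gives one silyl enol ether, and electrophilic bromination of silyl enol ethers with NBS is a standard route to α-bromo ketones. The product is a lachrymatory, polymerisable Michael acceptor and is not stored.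

Step 5
Reactants: 6 1-{4-[(tert-butyldimethylsilyl)oxy]-2-fluorophenyl}-3-[2-hydroxy-4-methoxy-6-(methoxymethoxy)phenyl]propane-1,3-dione; 9 1-bromo-3-methylbut-3-en-2-one
Product: 10 1-{4-[(tert-butyldimethylsilyl)oxy]-2-fluorophenyl}-3-[2-hydroxy-4-methoxy-6-(methoxymethoxy)phenyl]-2-(3-methyl-2-oxobut-3-en-1-yl)propane-1,3-dione
Conditions: K2CO3 (1.5 equiv), acetone, 0 °C → rt
Reagents that add atoms: none
Why: C-Alkylation of a β-diketone enolate with an α-halo ketone (SN2); the bromomethyl carbon is far more reactive than the α-substituted enone terminus, and the chelated phenol is less acidic and less nucleophilic than the diketone. Keeping the temperature at or below rt avoids displacement of fluoride by the enolate oxygen.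

Step 6
Reactants: 10 1-{4-[(tert-butyldimethylsilyl)oxy]-2-fluorophenyl}-3-[2-hydroxy-4-methoxy-6-(methoxymethoxy)phenyl]-2-(3-methyl-2-oxobut-3-en-1-yl)propane-1,3-dione
Product: 11 2-(2-fluoro-4-hydroxyphenyl)-5-hydroxy-7-methoxy-3-(3-methyl-2-oxobut-3-en-1-yl)-4H-chromen-4-one
Conditions: H2SO4 (cat.), AcOH/H2O (95:5), 70 °C
Reagents that add atoms: none
Why: Acid-catalysed cyclodehydration of a 2-hydroxyaryl 1,3-diketone (second stage of the Baker–Venkataraman flavone synthesis): the phenol adds to the ring B carbonyl and the six-membered hemiketal loses water, which should outrun furan formation from the 1,4-dicarbonyl unit. The same medium hydrolyses the MOM acetal and the aryl silyl ether, and since ring A is symmetric either ortho oxygen gives the same chromone.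

Step 7
Reactants: 11 2-(2-fluoro-4-hydroxyphenyl)-5-hydroxy-7-methoxy-3-(3-methyl-2-oxobut-3-en-1-yl)-4H-chromen-4-one
Product: 12 2-[2-fluoro-4-(methoxymethoxy)phenyl]-5-hydroxy-7-methoxy-3-(3-methyl-2-oxobut-3-en-1-yl)-4H-chromen-4-one
Conditions: MOMCl (1.1 equiv), iPr2NEt (1.5 equiv), CH2Cl2, 0 °C
Reagents that add atoms: chloromethyl methyl ether COCCl
Why: Selective O-alkylation: the 4'-hydroxyl is a free, acidic phenol (a vinylogous acid), whereas the 5-hydroxyl is chelated to the C4 carbonyl and does not react under mild amine base.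

Step 8
Reactants: 12 2-[2-fluoro-4-(methoxymethoxy)phenyl]-5-hydroxy-7-methoxy-3-(3-methyl-2-oxobut-3-en-1-yl)-4H-chromen-4-one
Product: 13 2-[2-fluoro-4-(methoxymethoxy)phenyl]-5-hydroxy-6-iodo-7-methoxy-3-(3-methyl-2-oxobut-3-en-1-yl)-4H-chromen-4-one
Conditions: BnMe3N·ICl2 (1.05 equiv), CaCO3, CH2Cl2/MeOH, rt
Reagents that add atoms: benzyltrimethylammonium dichloroiodate C[N+](C)(C)Cc1ccccc1.Cl[I-]Cl
Why: Electrophilic aromatic iodination directed ortho by the free 5-hydroxyl; with 5-hydroxy-7-alkoxyflavones this reagent is known to substitute C6 and not C8. The enone alkene is electron-poor, ring B is deactivated, and CaCO3 takes up the HCl so that the MOM ether survives.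

Step 9
Reactants: 13 2-[2-fluoro-4-(methoxymethoxy)phenyl]-5-hydroxy-6-iodo-7-methoxy-3-(3-methyl-2-oxobut-3-en-1-yl)-4H-chromen-4-one; 14 4,4,5,5-tetramethyl-2-[(E)-3-methylbut-1-en-1-yl]-1,3,2-dioxaborolane
Product: 15 2-[2-fluoro-4-(methoxymethoxy)phenyl]-5-hydroxy-7-methoxy-6-[(E)-3-methylbut-1-en-1-yl]-3-(3-methyl-2-oxobut-3-en-1-yl)-4H-chromen-4-one
Conditions: Pd(OAc)2 (5 mol %), SPhos (10 mol %), K3PO4, THF/H2O (10:1), 50 °C
Reagents that add atoms: none
Why: Suzuki–Miyaura coupling of an aryl iodide with an (E)-alkenylboronate, which proceeds with retention of alkene geometry. The bulky biarylphosphine serves the di-ortho-substituted, electron-rich iodide at moderate temperature, the C–F bond is inert to zerovalent palladium, and the mild phosphate base spares the enone.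

Step 10
Reactants: 15 2-[2-fluoro-4-(methoxymethoxy)phenyl]-5-hydroxy-7-methoxy-6-[(E)-3-methylbut-1-en-1-yl]-3-(3-methyl-2-oxobut-3-en-1-yl)-4H-chromen-4-one
Product: 16 2-[2-fluoro-4-(methoxymethoxy)phenyl]-7-methoxy-5-(methoxymethoxy)-6-[(E)-3-methylbut-1-en-1-yl]-3-(3-methyl-2-oxobut-3-en-1-yl)-4H-chromen-4-one
Conditions: MOMCl (4 equiv), iPr2NEt (6 equiv), Bu4NI (cat.), ClCH2CH2Cl, 50 °C
Reagents that add atoms: chloromethyl methyl ether COCCl
Why: MOM protection of the chelated, hindered 5-hydroxyl needs excess reagent and warming; an amine base is used because the enone and the C9 methylene would not tolerate NaH. The ether prevents phenoxide formation in step 12, which would switch off the chromone as an acceptor.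

Step 11
Reactants: 16 2-[2-fluoro-4-(methoxymethoxy)phenyl]-7-methoxy-5-(methoxymethoxy)-6-[(E)-3-methylbut-1-en-1-yl]-3-(3-methyl-2-oxobut-3-en-1-yl)-4H-chromen-4-one
Product: 17 2-[2-fluoro-4-(methoxymethoxy)phenyl]-3-[(2S)-2-hydroxy-3-methylbut-3-en-1-yl]-7-methoxy-5-(methoxymethoxy)-6-[(E)-3-methylbut-1-en-1-yl]-4H-chromen-4-one
Conditions: (R)-2-methyl-CBS-oxazaborolidine (0.5 equiv), catecholborane (2 equiv), toluene/CH2Cl2, −78 °C; MeOH quench
Reagents that add atoms: none
Why: Corey–Bakshi–Shibata reduction: the ketone binds the catalyst boron anti to its larger substituent, here the α-branched sp2 isopropenyl group, and hydride comes from the borane held on nitrogen; since the (S)-catalyst turns acetophenone into the (R)-alcohol, the (R)-catalyst should give the (S)-carbinol (large group also higher in CIP rank). Catecholborane at −78 °C is chosen so that 1,2-reduction outruns hydroboration and conjugate reduction; the chromone carbonyl, a vinylogous ester, is not reduced.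

Step 12
Reactants: 17 2-[2-fluoro-4-(methoxymethoxy)phenyl]-3-[(2S)-2-hydroxy-3-methylbut-3-en-1-yl]-7-methoxy-5-(methoxymethoxy)-6-[(E)-3-methylbut-1-en-1-yl]-4H-chromen-4-one
Product: 18 (10S)-oxepinoflavone: 7-methoxy-5,4'-bis(methoxymethoxy)-6-[(E)-3-methylbut-1-en-1-yl]flavone bridged C3–C9H2–C10H[C(CH3)=CH2]–O11–C2'
Conditions: KN(SiMe3)2 (1.2 equiv), 18-crown-6 (1.2 equiv), THF (0.01 M), 0 → 50 °C
Reagents that add atoms: none
Why: KN(SiMe3)2 deprotonates the C10 hydroxyl and the potassium alkoxide adds to C2' ipso to fluorine, giving a Meisenheimer-type anion whose charge runs from C1' through C2=C3 into the C4 carbonyl; loss of fluoride restores ring B. The closest known reaction type is the intramolecular SNAr etherification of ortho-fluoroaryl ketones and enones. The oxepine closes by ipso attack on the arene, a 7-exo closure with respect to the C2'–C3' π bond, helped by C9 and ring B being held cis on C2=C3. No stereocentre is formed: C10 was set in step 11 and its C–O bond is not broken, so the S configuration is carried over. The step needs O11–C2' formation to win over addition of the alkoxide to C2; that addition is a 5-endo-trig closure, geometrically disfavoured and reversible (even a pyranone opened to its phenoxide can re-close), whereas fluoride loss is irreversible. The 5-O-MOM group keeps the chromone from becoming a phenoxide, the 4'-O-MOM group is meta to C2' and does not oppose the anionic intermediate, and neither ether is attacked by the alkoxide or by the fluoride set free. High dilution suppresses intermolecular substitution.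

Step 13
Reactants: 18 (10S)-oxepinoflavone: 7-methoxy-5,4'-bis(methoxymethoxy)-6-[(E)-3-methylbut-1-en-1-yl]flavone bridged C3–C9H2–C10H[C(CH3)=CH2]–O11–C2'
Product: 19 (10S)-oxepinoflavone triethylsilyl peroxide: as 18 but with C10 bearing C(CH3)2–O–O–SiEt3
Conditions: Co(acac)2 (0.2 equiv), Et3SiH (3 equiv), O2 (1 atm), ClCH2CH2Cl, rt
Reagents that add atoms: triethylsilane CC[SiH](CC)CC; dioxygen O=O
Why: Mukaiyama–Isayama hydroperoxysilylation: a cobalt hydride formed from the divalent cobalt salt, silane and O2 transfers hydrogen to the CH2 terminus, the tertiary radical captures O2 and the peroxyl is silylated, so the addition is Markovnikov. 1,1-Disubstituted alkenes are the fastest class in this reaction, whereas the C6 alkene is 1,2-disubstituted and flanked by two ortho substituents and an isopropyl group. The new C–O carbon bears two methyl groups and is not stereogenic, and C10 is untouched.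

Step 14
Reactants: 19 (10S)-oxepinoflavone triethylsilyl peroxide: as 18 but with C10 bearing C(CH3)2–O–O–SiEt3
Product: 20 target: (10S)-5,4'-dihydroxy-10-(2-hydroperoxypropan-2-yl)-7-methoxy-6-[(E)-3-methylbut-1-en-1-yl]flavone bridged C3–C9H2–C10H–O11–C2'
Conditions: HCl (conc., 10 equiv), MeOH/THF (3:1), 0 → 35 °C
Reagents that add atoms: none
Why: Acid-catalysed solvolysis removes the triethylsilyl group from the peroxide and both MOM acetals (the 5-ether quickly, assisted by the peri carbonyl, the 4'-ether more slowly). Tertiary alkyl hydroperoxides tolerate dilute protic acid near room temperature, and Hock-type cleavage needs strong acid, so concentration and temperature are kept low.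

## Compound list

1 | 1-(2,6-dihydroxy-4-methoxyphenyl)ethan-1-one | CC(=O)c1c(O)cc(OC)cc1O | starting material
2 | 1-[2-hydroxy-4-methoxy-6-(methoxymethoxy)phenyl]ethan-1-one | CC(=O)c1c(O)cc(OC)cc1OCOC | intermediate
3 | 2-fluoro-4-hydroxybenzoic acid | O=C(O)c1ccc(O)cc1F | starting material
4 | tert-butyldimethylsilyl 4-[(tert-butyldimethylsilyl)oxy]-2-fluorobenzoate | CC(C)(C)[Si](C)(C)OC(=O)c1ccc(O[Si](C)(C)C(C)(C)C)cc1F | intermediate
5 | 4-[(tert-butyldimethylsilyl)oxy]-2-fluorobenzoyl chloride (not isolated) | O=C(Cl)c1ccc(O[Si](C)(C)C(C)(C)C)cc1F | intermediate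
6 | 1-{4-[(tert-butyldimethylsilyl)oxy]-2-fluorophenyl}-3-[2-hydroxy-4-methoxy-6-(methoxymethoxy)phenyl]propane-1,3-dione | COCOc1cc(OC)cc(O)c1C(=O)CC(=O)c1ccc(O[Si](C)(C)C(C)(C)C)cc1F | intermediate
7 | 3-methylbut-3-en-2-one | CC(=O)C(C)=C | starting material
8 | trimethyl[(3-methylbuta-1,3-dien-2-yl)oxy]silane (not isolated) | C=C(C)C(=C)O[Si](C)(C)C | intermediate
9 | 1-bromo-3-methylbut-3-en-2-one | C=C(C)C(=O)CBr | intermediate
10 | 1-{4-[(tert-butyldimethylsilyl)oxy]-2-fluorophenyl}-3-[2-hydroxy-4-methoxy-6-(methoxymethoxy)phenyl]-2-(3-methyl-2-oxobut-3-en-1-yl)propane-1,3-dione (racemic at C2, enolisable) | COCOc1cc(OC)cc(O)c1C(=O)C(CC(=O)C(C)=C)C(=O)c1ccc(O[Si](C)(C)C(C)(C)C)cc1F | intermediate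
11 | 2-(2-fluoro-4-hydroxyphenyl)-5-hydroxy-7-methoxy-3-(3-methyl-2-oxobut-3-en-1-yl)-4H-chromen-4-one | COc1cc2oc(-c3ccc(O)cc3F)c(CC(=O)C(C)=C)c(=O)c2c(O)c1 | intermediate
12 | 2-[2-fluoro-4-(methoxymethoxy)phenyl]-5-hydroxy-7-methoxy-3-(3-methyl-2-oxobut-3-en-1-yl)-4H-chromen-4-one | COc1cc2oc(-c3ccc(OCOC)cc3F)c(CC(=O)C(C)=C)c(=O)c2c(O)c1 | intermediate
13 | 2-[2-fluoro-4-(methoxymethoxy)phenyl]-5-hydroxy-6-iodo-7-methoxy-3-(3-methyl-2-oxobut-3-en-1-yl)-4H-chromen-4-one | COc1cc2oc(-c3ccc(OCOC)cc3F)c(CC(=O)C(C)=C)c(=O)c2c(O)c1I | intermediate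
14 | 4,4,5,5-tetramethyl-2-[(E)-3-methylbut-1-en-1-yl]-1,3,2-dioxaborolane | CC(C)/C=C/B1OC(C)(C)C(C)(C)O1 | starting material
15 | 2-[2-fluoro-4-(methoxymethoxy)phenyl]-5-hydroxy-7-methoxy-6-[(E)-3-methylbut-1-en-1-yl]-3-(3-methyl-2-oxobut-3-en-1-yl)-4H-chromen-4-one | COc1cc2oc(-c3ccc(OCOC)cc3F)c(CC(=O)C(C)=C)c(=O)c2c(O)c1/C=C/C(C)C | intermediate
16 | 2-[2-fluoro-4-(methoxymethoxy)phenyl]-7-methoxy-5-(methoxymethoxy)-6-[(E)-3-methylbut-1-en-1-yl]-3-(3-methyl-2-oxobut-3-en-1-yl)-4H-chromen-4-one | COc1cc2oc(-c3ccc(OCOC)cc3F)c(CC(=O)C(C)=C)c(=O)c2c(OCOC)c1/C=C/C(C)C | intermediate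
17 | 2-[2-fluoro-4-(methoxymethoxy)phenyl]-3-[(2S)-2-hydroxy-3-methylbut-3-en-1-yl]-7-methoxy-5-(methoxymethoxy)-6-[(E)-3-methylbut-1-en-1-yl]-4H-chromen-4-one | COc1cc2oc(-c3ccc(OCOC)cc3F)c(C[C@H](O)C(C)=C)c(=O)c2c(OCOC)c1/C=C/C(C)C | intermediate
18 | (10S)-oxepinoflavone: 7-methoxy-5,4'-bis(methoxymethoxy)-6-[(E)-3-methylbut-1-en-1-yl]flavone bridged C3–C9H2–C10H[C(CH3)=CH2]–O11–C2' | COc1cc2oc3c(c(=O)c2c(OCOC)c1/C=C/C(C)C)C[C@@H](C(C)=C)Oc1cc(OCOC)ccc1-3 | intermediate
19 | (10S)-oxepinoflavone triethylsilyl peroxide: as 18 with C10 bearing C(CH3)2–O–O–SiEt3 | COc1cc2oc3c(c(=O)c2c(OCOC)c1/C=C/C(C)C)C[C@@H](C(C)(C)OO[Si](CC)(CC)CC)Oc1cc(OCOC)ccc1-3 | intermediate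
20 | (10S)-5,4'-dihydroxy-10-(2-hydroperoxypropan-2-yl)-7-methoxy-6-[(E)-3-methylbut-1-en-1-yl]flavone bridged C3–C9H2–C10H–O11–C2' (CNP0171472.1) | COc1cc2oc3c(c(=O)c2c(O)c1/C=C/C(C)C)C[C@@H](C(C)(C)OO)Oc1cc(O)ccc1-3 | target

## Step count and risks

Total step count: 14. Longest linear sequence: 12 steps (steps 1, 3, 5, 6, 7, 8, 9, 10, 11, 12, 13, 14); steps 2 and 4 are side branches.

**Step 12 (key step).**
- What may go wrong: activation of C2' through the electron-rich 5,7-dioxygenated chromone may be too weak, so that substitution is slower than isomerisation of the alkoxide into the ring-opened phenoxide or base-induced degradation of the allylic alkoxide.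
- Fallback: it sets out from 2 and returns at 18, and forms the same bond by metal catalysis on a chloride. 2-Chloro-4-hydroxybenzoic acid F1 is taken through the chemistry of steps 2–11:
  - bis-silylation to tert-butyldimethylsilyl 4-[(tert-butyldimethylsilyl)oxy]-2-chlorobenzoate F2;
  - conversion into 4-[(tert-butyldimethylsilyl)oxy]-2-chlorobenzoyl chloride F3;
  - acylation of the dianion of 2 to the chloro diketone F4;
  - alkylation with 9 to the chloro triketone F5;
  - cyclodehydration to the 2'-chloro-5,4'-dihydroxyflavone F6;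
  - 4'-O-MOM ether F7, 6-iodide F8 and the alkenylated 2'-chloroflavone F9 (the C–Cl bond is left alone by the catalyst that couples the iodide);
  - the bis-MOM enone F10 and its reduction to the (S)-2'-chloro carbinol F11.
- F11 would then be closed with Pd(OAc)2, 2-(di-tert-butylphosphino)-1,1'-binaphthyl and Cs2CO3 in toluene at 80 °C. Zerovalent palladium inserts into the C2'–Cl bond and reductive elimination from the aryl palladium alkoxide forms O11–C2' without touching C10.

**Step 13.**
- What may go wrong: hydrogen-atom transfer to the C6 alkene, giving a benzylic radical that is oxygenated, or inhibition of the chain, so that the isopropenyl group is not functionalised cleanly.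
- Fallback: it sets out from 18 and returns at 20, and uses an ionic, sterically governed addition. Hydroperoxymercuration with Hg(OAc)2 and concentrated H2O2 in THF at 0 °C would give the β-(acetoxymercurio) hydroperoxide F12, the 1,1-disubstituted alkene reacting far faster than the hindered trans-1,2-disubstituted one. Alkaline NaBH4 replaces mercury by hydrogen to give the bis-MOM tertiary hydroperoxide F13, which under the conditions of step 14 gives 20.

**Step 11.**
- What may go wrong: poor facial selectivity if the catalyst does not tell the isopropenyl group from the bulky CH2–chromone group, or conjugate reduction of the terminal enone.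
- Fallback: it sets out from 16 and returns at 17. Luche reduction (NaBH4, CeCl3·7H2O, MeOH, −40 °C) would give the racemic carbinol F14. Sharpless kinetic resolution (Ti(OiPr)4, D-(−)-diisopropyl tartrate, tert-butyl hydroperoxide in deficit, 4 Å sieves, CH2Cl2, −20 °C) would epoxidise the (R)-enantiomer to the erythro epoxy alcohol F15 and leave the (S)-carbinol 17. The titanium reagent oxidises only the allylic alcohol, not the C6 alkene.

**Step 5.**
- What may go wrong: Michael addition to, or polymerisation of, the bromo enone 9 in place of SN2 alkylation, and loss of the reagent on handling.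
- Fallback: it sets out from 6 and returns at 11, and brings in the isopropenyl ketone after the flavone is formed.
  - Diketone 6 would be alkylated with commercial 2-bromo-N-methoxy-N-methylacetamide (K2CO3, NaI, acetone, rt) to the diketone amide F16.
  - The acid of step 6 would convert this into the flavone-3-acetic N-methoxy-N-methylamide F17.
  - Isopropenylmagnesium bromide, CH2=C(CH3)MgBr (3.5 equiv, THF, −20 → 0 °C), would then give 11. Two equivalents turn the phenols into magnesium phenoxides, which also shield the chromone, and the third adds to the amide, whose chelated adduct releases the enone on work-up.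

**Step 14.**
- What may go wrong: acid-induced rearrangement of the hydroperoxide or acid-promoted reaction of the C6 alkene with the 5-hydroxyl before the 4'-ether is cleaved.
- Fallback: it sets out from 18 and returns at 20, and moves the acetal cleavage in front of the peroxidation. Et3SiOSO2CF3 with 2,2'-bipyridyl in CH2Cl2 at 0 °C would convert both aryl MOM ethers of 18 directly into the bis(triethylsilyl) ether F18. The conditions of step 13 would give the tris(triethylsilyl) compound F19, and Bu4NF buffered with AcOH in THF at 0 °C would remove all three silyl groups to give 20.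

## Further compounds

F1 | step 12 | 2-chloro-4-hydroxybenzoic acid (purchased) | O=C(O)c1ccc(O)cc1Cl
F2 | step 12 | tert-butyldimethylsilyl 4-[(tert-butyldimethylsilyl)oxy]-2-chlorobenzoate | CC(C)(C)[Si](C)(C)OC(=O)c1ccc(O[Si](C)(C)C(C)(C)C)cc1Cl
F3 | step 12 | 4-[(tert-butyldimethylsilyl)oxy]-2-chlorobenzoyl chloride | O=C(Cl)c1ccc(O[Si](C)(C)C(C)(C)C)cc1Cl
F4 | step 12 | 1-{4-[(tert-butyldimethylsilyl)oxy]-2-chlorophenyl}-3-[2-hydroxy-4-methoxy-6-(methoxymethoxy)phenyl]propane-1,3-dione | COCOc1cc(OC)cc(O)c1C(=O)CC(=O)c1ccc(O[Si](C)(C)C(C)(C)C)cc1Cl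
F5 | step 12 | 1-{4-[(tert-butyldimethylsilyl)oxy]-2-chlorophenyl}-3-[2-hydroxy-4-methoxy-6-(methoxymethoxy)phenyl]-2-(3-methyl-2-oxobut-3-en-1-yl)propane-1,3-dione | COCOc1cc(OC)cc(O)c1C(=O)C(CC(=O)C(C)=C)C(=O)c1ccc(O[Si](C)(C)C(C)(C)C)cc1Cl
F6 | step 12 | 2-(2-chloro-4-hydroxyphenyl)-5-hydroxy-7-methoxy-3-(3-methyl-2-oxobut-3-en-1-yl)-4H-chromen-4-one | COc1cc2oc(-c3ccc(O)cc3Cl)c(CC(=O)C(C)=C)c(=O)c2c(O)c1
F7 | step 12 | 2-[2-chloro-4-(methoxymethoxy)phenyl]-5-hydroxy-7-methoxy-3-(3-methyl-2-oxobut-3-en-1-yl)-4H-chromen-4-one | COc1cc2oc(-c3ccc(OCOC)cc3Cl)c(CC(=O)C(C)=C)c(=O)c2c(O)c1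
F8 | step 12 | 2-[2-chloro-4-(methoxymethoxy)phenyl]-5-hydroxy-6-iodo-7-methoxy-3-(3-methyl-2-oxobut-3-en-1-yl)-4H-chromen-4-one | COc1cc2oc(-c3ccc(OCOC)cc3Cl)c(CC(=O)C(C)=C)c(=O)c2c(O)c1I
F9 | step 12 | 2-[2-chloro-4-(methoxymethoxy)phenyl]-5-hydroxy-7-methoxy-6-[(E)-3-methylbut-1-en-1-yl]-3-(3-methyl-2-oxobut-3-en-1-yl)-4H-chromen-4-one | COc1cc2oc(-c3ccc(OCOC)cc3Cl)c(CC(=O)C(C)=C)c(=O)c2c(O)c1/C=C/C(C)C
F10 | step 12 | 2-[2-chloro-4-(methoxymethoxy)phenyl]-7-methoxy-5-(methoxymethoxy)-6-[(E)-3-methylbut-1-en-1-yl]-3-(3-methyl-2-oxobut-3-en-1-yl)-4H-chromen-4-one | COc1cc2oc(-c3ccc(OCOC)cc3Cl)c(CC(=O)C(C)=C)c(=O)c2c(OCOC)c1/C=C/C(C)C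
F11 | step 12 | 2-[2-chloro-4-(methoxymethoxy)phenyl]-3-[(2S)-2-hydroxy-3-methylbut-3-en-1-yl]-7-methoxy-5-(methoxymethoxy)-6-[(E)-3-methylbut-1-en-1-yl]-4H-chromen-4-one | COc1cc2oc(-c3ccc(OCOC)cc3Cl)c(C[C@H](O)C(C)=C)c(=O)c2c(OCOC)c1/C=C/C(C)C
F12 | step 13 | (10S)-oxepinoflavone bis-MOM ether with C10 bearing C(CH3)(CH2HgOAc)OOH (epimers at that carbon) | COc1cc2oc3c(c(=O)c2c(OCOC)c1/C=C/C(C)C)C[C@@H](C(C)(C[Hg]OC(C)=O)OO)Oc1cc(OCOC)ccc1-3
F13 | step 13 | (10S)-oxepinoflavone bis-MOM ether with C10 bearing C(CH3)2OOH | COc1cc2oc3c(c(=O)c2c(OCOC)c1/C=C/C(C)C)C[C@@H](C(C)(C)OO)Oc1cc(OCOC)ccc1-3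
F14 | step 11 | racemic 2-[2-fluoro-4-(methoxymethoxy)phenyl]-3-(2-hydroxy-3-methylbut-3-en-1-yl)-7-methoxy-5-(methoxymethoxy)-6-[(E)-3-methylbut-1-en-1-yl]-4H-chromen-4-one | COc1cc2oc(-c3ccc(OCOC)cc3F)c(CC(O)C(C)=C)c(=O)c2c(OCOC)c1/C=C/C(C)C
F15 | step 11 | 2-[2-fluoro-4-(methoxymethoxy)phenyl]-3-{(2R)-2-hydroxy-2-[(2S)-2-methyloxiran-2-yl]ethyl}-7-methoxy-5-(methoxymethoxy)-6-[(E)-3-methylbut-1-en-1-yl]-4H-chromen-4-one | COc1cc2oc(-c3ccc(OCOC)cc3F)c(C[C@@H](O)[C@]4(C)CO4)c(=O)c2c(OCOC)c1/C=C/C(C)C
F16 | step 5 | 3-{4-[(tert-butyldimethylsilyl)oxy]-2-fluorobenzoyl}-4-[2-hydroxy-4-methoxy-6-(methoxymethoxy)phenyl]-N-methoxy-N-methyl-4-oxobutanamide | COCOc1cc(OC)cc(O)c1C(=O)C(CC(=O)N(C)OC)C(=O)c1ccc(O[Si](C)(C)C(C)(C)C)cc1F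
F17 | step 5 | 2-[2-(2-fluoro-4-hydroxyphenyl)-5-hydroxy-7-methoxy-4-oxo-4H-chromen-3-yl]-N-methoxy-N-methylacetamide | COc1cc2oc(-c3ccc(O)cc3F)c(CC(=O)N(C)OC)c(=O)c2c(O)c1
F18 | step 14 | (10S)-oxepinoflavone as 18 with both MOM ethers replaced by triethylsilyl ethers | COc1cc2oc3c(c(=O)c2c(O[Si](CC)(CC)CC)c1/C=C/C(C)C)C[C@@H](C(C)=C)Oc1cc(O[Si](CC)(CC)CC)ccc1-3
F19 | step 14 | (10S)-oxepinoflavone 5,4'-bis(triethylsilyl) ether with C10 bearing C(CH3)2–O–O–SiEt3 | COc1cc2oc3c(c(=O)c2c(O[Si](CC)(CC)CC)c1/C=C/C(C)C)C[C@@H](C(C)(C)OO[Si](CC)(CC)CC)Oc1cc(O[Si](CC)(CC)CC)ccc1-3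
A1 | alternative 1 | (S)-5-(3,5-dimethoxyphenoxy)-2-(1-methoxy-2-methyl-1-oxopropan-2-yl)-8-[(triisopropylsilyl)oxy]-2,3-dihydro-1-benzoxepine-4-carboxylic acid | COc1cc(OC)cc(OC2=C(C(=O)O)C[C@@H](C(C)(C)C(=O)OC)Oc3cc(O[Si](C(C)C)(C(C)C)C(C)C)ccc23)c1
A2 | alternative 1 | 5,7-dimethoxy oxepine-fused flavone with quaternary methyl ester carbon on C10 and 4'-O-triisopropylsilyl | COc1cc(OC)c2c(c1)oc1c(c2=O)C[C@@H](C(C)(C)C(=O)OC)Oc2cc(O[Si](C(C)C)(C(C)C)C(C)C)ccc2-1
A3 | alternative 2 | 2-ethynyl-5-hydroxy-7-methoxy-6-[(E)-3-methylbut-1-en-1-yl]chromone whose C3 chain CH2–CH(isopropenyl)–O carries a 1,3-bis(trimethylsilyloxy)buta-1,3-dien-1-yl group | COc1cc2oc(C#C)c(C[C@@H](C(C)=C)OC(O[Si](C)(C)C)=CC(O[Si](C)(C)C)=C)c(=O)c2c(O)c1/C=C/C(C)C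
A4 | alternative 2 | isopropenyl analogue of the target with free 5- and 4'-hydroxyls | COc1cc2oc3c(c(=O)c2c(O)c1/C=C/C(C)C)C[C@@H](C(C)=C)Oc1cc(O)ccc1-3
A5 | alternative 3 | methyl 4-[(tert-butyldimethylsilyl)oxy]-2-{[(3S)-6-(2-hydroxy-4,6-dimethoxyphenyl)-2-methyl-6-oxohex-1-en-3-yl]oxy}benzoate | COC(=O)c1ccc(O[Si](C)(C)C(C)(C)C)cc1O[C@H](C(C)=C)CCC(=O)c1c(O)cc(OC)cc1OC
A6 | alternative 3 | 4-aroyl-5-hydroxy-2,3-dihydro-1-benzoxepine (enol form of the 1,3-diketone) with 2-isopropenyl and 8-O-tert-butyldimethylsilyl | OC1=C(C(=O)c2c(O)cc(OC)cc2OC)C[C@@H](C(C)=C)Oc2cc(O[Si](C)(C)C(C)(C)C)ccc12
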